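The readings are simulated with made-up constants; noise was put on by code.

Begin at the end.

| flask | substrate | reagent | free catalyst | remark | time |
|---|---|---|---|---|---|
| elm | 0.10 M | 0.47 equiv | 3 mol% | run made earlier |  |
| birch | 0.10 M | 1 equiv | 3 mol% | run made earlier |  |
| alder | 0.10 M | 0.70 equiv | 6 mol% | run made earlier |  |
| violet | 0.10 M | 0.700 equiv | 3 mol% |  | 12 h |
| blue | 0.10 M | 0.700 equiv | 3 mol% |  | 15 h |

- elm (time / h: target / %, substrate / %): 0.500: 2, 75; 1.33: 0, 52; 2.50: 7, 36; 4.00: 9, 17; 6.00: 14, 12; 8.00: 22, 10; 10.0: 22, 8
- birch (time / h: target / %, substrate / %): 1.33: 3, 52; 3.00: 12, 26; 4.00: 16, 19; 6.00: 21, 12; 8.00: 29, 3; 10.0: 36, 4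
- alder (time / h: target / %, substrate / %): 0.833: 5, 52; 1.33: 5, 37; 2.50: 14, 19; 5.00: 28, 6; 10.0: 46, 2

(scatter of a reading: 2 percentage points)



* which of the two there is more of at the end, violet (target / isomer of the product)
* which of the two there is more of at the end, blue (target / isomer of the product)
* final target, as a percentage of the substrate charged, in violet
* final target, as a percentage of the substrate charged, in blue

Where can violet and blue end? If one reagent makes one target, then reagent at 0.700 equiv is the limiting reagent, and target stands under a ceiling of 70.0 % of the substrate charged.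

How fast is that ceiling approached, and can the substrate tell me? Not by itself, since the readings of elm and birch both show 52 % of substrate at 1.33 h, although birch holds twice the reagent of elm, and so I watch the reagent instead.

What do you read from it? Alder, with the 0.70 equiv of violet and blue but 6 mol% of free catalyst, shows a reading of 46 % of target at 10.0 h, which gives 0.107 h⁻¹, and scaled in proportion to 3 mol%, which is my own assumption, this becomes 0.0535 h⁻¹. This is the reagent clock κ, the pseudo-first-order constant of reagent spending, ln(charge/(charge − target)) divided by time, with target read as spent reagent.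

Where is that weak? Read the same way at 3 mol%, elm gives 0.0631 h⁻¹ and birch 0.0446 h⁻¹, so the κ from alder lies between these two readings, and I carry their spread as its uncertainty, with the early lag folded in.

What do you commit to? Ceiling times (1 − e^(−κt)) gives me 33.2 % for violet and 38.6 % for blue.

And the isomer of the product? No earlier run reads it, and target drops by no more than 2 percentage points in any of them, so I put target ahead in both flasks, as a judgement.

The forecast says 30 % and 35 %, lower than my figures, and also puts target ahead, adding: “I assume it stays minor, though this is uncertain.”

Violet gave 33.6 % and blue 37.9 %, with target ahead of the isomer of the product's 5.65 % and 8.22 %.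

    substrate + free catalyst → free catalyst + open intermediate (k = 0.0660 L mol⁻¹ s⁻¹)
    free catalyst + open intermediate ⇌ catalyst intermediate (K = 420 L mol⁻¹, k = 0.0240 L mol⁻¹ s⁻¹)
    reagent + catalyst intermediate → free catalyst + target (k = 0.0130 L mol⁻¹ s⁻¹)
    target ⇌ isomer of the product (K = 1.00, k = 8.20 × 10⁻⁶ s⁻¹)
    2 free catalyst ⇌ resting dimer, settled at all times (K = 170 L mol⁻¹)
    substrate ⇌ dormant form (K = 2.90, k = 3.30 × 10⁻⁵ s⁻¹)

The clock's figures for these flasks were 33.2 % and 38.6 %. Left until 150 h, blue holds 35.0 % of target beside 35.0 % of the isomer of the product, with 0 % of its reagent left, and together the two come to the ceiling of 70.0 %. Scaled to a flask like blue with 1.2 mol% of free catalyst, the clock gives 19.2 % of target at 15 h, and that flask gave 18.5 %.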